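**Assumption:** the target is taken exactly as the stereoisomer in the SMILES. Centres α to the ester, to a lactam carbonyl or to the ketone in compounds 3–20 are carried as epimer mixtures, because the last step re-equilibrates them. Local numbering: oxaquinolizidine O1–C9a (2R,3S,9R,9aS); quinolizidin-2-one C1–C9a (1R,3R,9S,9aS).

## Retrosynthetic overview

1. Target 21 ⇐ macrocyclic bis-iminium 20 in one pot: the hydroxyl traps one iminium (oxazine ring) and the ketone enol attacks the other (Mannich, piperidone ring). Six stereocentres equilibrate under control of the fixed carbinol/methyl pair.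
2. 20 ⇐ macrocyclic bis-lactam 18 by double lactam hydrosilylation; 18 ⇐ acyclic enone 17 by macrocyclising aza-Michael addition (N–CH2 bond).
3. 17 ⇐ amino alcohol lactam 13 + chloro ester Weinreb amide 5 (N-alkylation/lactamisation), then isopropenyl ketone formation.
4. 13 and 5 both ⇐ chloro ester acid 3 (monomethyl azelate + 1-bromo-3-chloropropane); the carbinol/methyl pair comes from a ketoreductase dynamic kinetic resolution of β-ketonitrile 8.
5. Ring order: lactam B (step 6) → lactam A (step 7) → macrocycle (step 9) → oxazine and piperidone rings together (step 10).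

## Route

**Step 1**
Reactants: 1 monomethyl azelate (9-methoxy-9-oxononanoic acid); 2 1-bromo-3-chloropropane
Product: 3 11-chloro-8-(methoxycarbonyl)undecanoic acid (racemic)
Conditions: LiN(iPr)2 (2.2 equiv), THF/DMPU, −78 °C; then 2, −78 → 0 °C; aq. HCl
Reagents that add atoms: none
Why: Ester enolate alkylation of the carboxylate/enolate dianion: the second equivalent of base deprotonates only α to the ester (the lithium carboxylate protects the acid end) and the enolate displaces bromide in preference to chloride; the new centre is deliberately racemic because it is erased at the enamine stage of step 10.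

**Step 2**
Reactants: 3 11-chloro-8-(methoxycarbonyl)undecanoic acid
Product: 5 methyl 2-(3-chloropropyl)-9-[methoxy(methyl)amino]-9-oxononanoate, via acyl imidazolide 4 (not isolated)
Conditions: CDI (1.1 equiv), CH2Cl2, 0 °C → rt until CO2 evolution ends; then MeNH(OMe)·HCl, rt
Reagents that add atoms: N,O-dimethylhydroxylamine hydrochloride, CNOC.Cl
Why: Activation of the acid as its N-acylimidazole followed by Weinreb amide formation (nucleophilic acyl substitution), the hydrochloride protonating the acylimidazole and so speeding the aminolysis; the α-branched methyl ester and the primary chloride are untouched and no stereocentre is involved.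

**Step 3**
Reactants: 3 11-chloro-8-(methoxycarbonyl)undecanoic acid; 6 propionitrile
Product: 8 methyl 2-(3-chloropropyl)-10-cyano-9-oxoundecanoate, via acid chloride 7 (not isolated)
Conditions: (COCl)2, DMF (cat.), CH2Cl2; concentrate; add to 6/LiN(iPr)2 (2.2 equiv each), THF, −78 °C; aq. NH4Cl
Reagents that add atoms: none
Why: C-acylation of a nitrile anion (Claisen-type condensation) by the acid chloride, which at −78 °C reacts far faster than the α-branched ester; the second equivalent of anion takes up the acidic β-ketonitrile proton and prevents double acylation, and both stereocentres are left undefined because step 4 resolves them dynamically.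

**Step 4**
Reactants: 8 methyl 2-(3-chloropropyl)-10-cyano-9-oxoundecanoate
Product: 9 methyl (9R,10S)-2-(3-chloropropyl)-10-cyano-9-hydroxyundecanoate (1:1 at C2)
Conditions: ketoreductase (anti-(9R,10S)-selective, chosen from a commercial panel), NADP+ (cat.), iPrOH, phosphate buffer pH 7.5/DMSO, 30 °C
Reagents that add atoms: none
Why: Biocatalytic ketone reduction with dynamic kinetic resolution: the α-cyano C–H (pKa about 11) racemises in the buffer faster than reduction, so the whole ketone is drained into the anti (9R,10S) alcohol with the enzyme fixing both centres, while the remote ester α-centre stays a mixture.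

**Step 5**
Reactants: 9 methyl (9R,10S)-2-(3-chloropropyl)-10-cyano-9-hydroxyundecanoate
Product: 10 methyl (9R,10S)-2-(3-azidopropyl)-10-cyano-9-hydroxyundecanoate
Conditions: NaN3, NaI (cat.), DMF, 60 °C
Reagents that add atoms: sodium azide, [Na+].[N-]=[N+]=[N-]
Why: SN2 azidation of the primary chloride; azide is too weak a base to epimerise the α-cyano centre or to cause retro-aldol cleavage.

**Step 6**
Reactants: 10 methyl (9R,10S)-2-(3-azidopropyl)-10-cyano-9-hydroxyundecanoate
Product: 13 3-[(7R,8S)-9-amino-7-hydroxy-8-methylnonyl]piperidin-2-one, via amino ester nitrile 11 (not isolated), via lactam nitrile 12 (not isolated)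
Conditions: H2 (5 bar), Raney Ni, NH3/MeOH, rt → 45 °C
Reagents that add atoms: none
Why: Catalytic hydrogenation: the azide is reduced first and the δ-amino ester closes spontaneously to six-membered lactam B, then the nitrile is reduced to the primary amine (ammonia suppresses secondary amine formation); the two set stereocentres are not touched.

**Step 7**
Reactants: 13 3-[(7R,8S)-9-amino-7-hydroxy-8-methylnonyl]piperidin-2-one; 5 methyl 2-(3-chloropropyl)-9-[methoxy(methyl)amino]-9-oxononanoate
Product: 15 7-{1-[(2S,3R)-3-hydroxy-2-methyl-9-(2-oxopiperidin-3-yl)nonyl]-2-oxopiperidin-3-yl}-N-methoxy-N-methylheptanamide, via secondary amine ester 14 (not isolated)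
Conditions: NaI (20 mol %), K2CO3, MeCN, 75 °C
Reagents that add atoms: none
Why: Iodide-catalysed amine N-alkylation followed by spontaneous δ-lactamisation, which builds lactam A and removes the secondary amine from further alkylation; the lactam N–H of 13, the hydroxyl and the Weinreb amide do not react under carbonate, and no stereocentre is affected.

**Step 8**
Reactants: 15 bis-lactam Weinreb amide; 16 isopropenylmagnesium bromide
Product: 17 1-[(2S,3R)-3-hydroxy-2-methyl-9-(2-oxopiperidin-3-yl)nonyl]-3-(8-methyl-7-oxonon-8-en-1-yl)piperidin-2-one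
Conditions: CH2=C(CH3)MgBr (4 equiv), THF, −20 → 0 °C; cold 1 M HCl/NH4Cl quench
Reagents that add atoms: none
Why: Weinreb ketone synthesis: after deprotonating N–H and O–H the Grignard reagent adds once to the N-methoxy amide and the chelated tetrahedral intermediate collapses only on quench, tertiary lactams being inert at 0 °C; the acidic quench keeps the released hydroxylamine from adding to the enone.

**Step 9**
Reactants: 17 acyclic enone bis-lactam
Product: 18 macrocyclic bis-lactam keto alcohol (24-membered ring): N of lactam B–CH2–CH(CH3)–C(=O)–(CH2)6–C3 of lactam A, and N of lactam A–CH2–CH(CH3)–CH(OH)–(CH2)6–C3 of lactam B; carbinol R, adjacent methyl carbon S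
Conditions: KOtBu (0.3 equiv), THF/tBuOH (10:1), 1 mM (slow addition), 0 °C → rt
Reagents that add atoms: none
Why: Intramolecular aza-Michael addition of the lactam amidate (the most acidic site) to the α-methyl enone; the addition is reversible, so high dilution funnels oligomers to the monomeric ring, and the new methyl-bearing centre (α to the ketone) forms as a mixture that is corrected in step 10.

**Step 10**
Reactants: 18 macrocyclic bis-lactam keto alcohol
Product: 21 target CNP0236330.1 (oxaquinolizidine 2R,3S,9R,9aS; quinolizidinone 1R,3R,9S,9aS), via bis-enamine 19 (not isolated), via bis-iminium 20 (not isolated)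
Conditions: IrCl(CO)(PPh3)2 (2 mol %), (HMe2Si)2O (5 equiv), toluene, rt; then CF3CO2H, MeOH, 50 °C, 24 h; then K2CO3, MeOH/H2O, rt
Reagents that add atoms: none
Why: Proposed new method: chemoselective hydrosilylation of both tertiary lactams (ketone tolerated; any O-silylation is undone by the acid) gives N,O-silyl hemiaminals that collapse to bis-enamine 19, and acid turns this into bis-iminium 20, in which the hydroxyl closes the N,O-acetal on one iminium and the ketone enol attacks the other (intramolecular Mannich reaction). Iminium–enamine tautomerism, N,O-acetal reopening, retro-Mannich/Mannich and enolisation keep C9/C9a of the oxaquinolizidine and C1/C3/C9/C9a of the quinolizidinone equilibrating. What should remain is the all-equatorial trans-fused oxaquinolizidine and the trans-fused quinolizidinone with equatorial 3-methyl and 9-chain and axial 1-chain (no peri clash), matched through the macrocycle to the fixed (R)-carbinol/(S)-methyl pair. The closest known reaction types are the iridium-catalysed reductive Mannich cyclisation of lactams, the acid-mediated closure of 1-oxaquinolizidines from hydroxy iminium ions, and the Mannich equilibration of 2-quinolizidinones.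

## Compound list

1 | monomethyl azelate (9-methoxy-9-oxononanoic acid) | COC(=O)CCCCCCCC(=O)O | starting material
2 | 1-bromo-3-chloropropane | ClCCCBr | starting material
3 | 11-chloro-8-(methoxycarbonyl)undecanoic acid (racemic) | COC(=O)C(CCCCl)CCCCCCC(=O)O | intermediate
4 | methyl 2-(3-chloropropyl)-9-(1H-imidazol-1-yl)-9-oxononanoate (acyl imidazolide, not isolated) | COC(=O)C(CCCCl)CCCCCCC(=O)n1ccnc1 | intermediate
5 | methyl 2-(3-chloropropyl)-9-[methoxy(methyl)amino]-9-oxononanoate | COC(=O)C(CCCCl)CCCCCCC(=O)N(C)OC | intermediate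
6 | propionitrile | CCC#N | starting material
7 | methyl 9-chloro-2-(3-chloropropyl)-9-oxononanoate (acid chloride, not isolated) | COC(=O)C(CCCCl)CCCCCCC(=O)Cl | intermediate
8 | methyl 2-(3-chloropropyl)-10-cyano-9-oxoundecanoate (stereoisomer mixture) | COC(=O)C(CCCCl)CCCCCCC(=O)C(C)C#N | intermediate
9 | methyl (9R,10S)-2-(3-chloropropyl)-10-cyano-9-hydroxyundecanoate (1:1 at C2) | COC(=O)C(CCCCl)CCCCCC[C@@H](O)[C@@H](C)C#N | intermediate
10 | methyl (9R,10S)-2-(3-azidopropyl)-10-cyano-9-hydroxyundecanoate | COC(=O)C(CCCN=[N+]=[N-])CCCCCC[C@@H](O)[C@@H](C)C#N | intermediate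
11 | methyl (9R,10S)-2-(3-aminopropyl)-10-cyano-9-hydroxyundecanoate (not isolated) | COC(=O)C(CCCN)CCCCCC[C@@H](O)[C@@H](C)C#N | intermediate
12 | (2S,3R)-3-hydroxy-2-methyl-9-(2-oxopiperidin-3-yl)nonanenitrile (not isolated) | O=C1NCCCC1CCCCCC[C@@H](O)[C@@H](C)C#N | intermediate
13 | 3-[(7R,8S)-9-amino-7-hydroxy-8-methylnonyl]piperidin-2-one | O=C1NCCCC1CCCCCC[C@@H](O)[C@@H](C)CN | intermediate
14 | methyl 2-[3-({(2S,3R)-3-hydroxy-2-methyl-9-(2-oxopiperidin-3-yl)nonyl}amino)propyl]-9-[methoxy(methyl)amino]-9-oxononanoate (not isolated) | COC(=O)C(CCCNC[C@H](C)[C@H](O)CCCCCCC1CCCNC1=O)CCCCCCC(=O)N(C)OC | intermediate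
15 | 7-{1-[(2S,3R)-3-hydroxy-2-methyl-9-(2-oxopiperidin-3-yl)nonyl]-2-oxopiperidin-3-yl}-N-methoxy-N-methylheptanamide | O=C1N(C[C@H](C)[C@H](O)CCCCCCC2CCCNC2=O)CCCC1CCCCCCC(=O)N(C)OC | intermediate
16 | isopropenylmagnesium bromide | CC(=C)[Mg]Br | starting material
17 | 1-[(2S,3R)-3-hydroxy-2-methyl-9-(2-oxopiperidin-3-yl)nonyl]-3-(8-methyl-7-oxonon-8-en-1-yl)piperidin-2-one | O=C1N(C[C@H](C)[C@H](O)CCCCCCC2CCCNC2=O)CCCC1CCCCCCC(=O)C(C)=C | intermediate
18 | macrocyclic bis-lactam keto alcohol (carbinol R, adjacent CH(CH3) S; other three centres mixed) | O=C1N2CCCC1CCCCCCC(=O)C(C)CN1CCCC(C1=O)CCCCCC[C@@H](O)[C@@H](C)C2 | intermediate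
19 | macrocyclic bis-enamine (each lactam N–C(=O)–CH now N–CH=C; not isolated) | C1(=CN2CCC1)CCCCCCC(=O)C(C)CN1C=C(CCC1)CCCCCC[C@@H](O)[C@@H](C)C2 | intermediate
20 | macrocyclic bis-iminium (two 2,3,4,5-tetrahydropyridinium rings, trifluoroacetate counter-ions; not isolated) | C1=[N+]2CCCC1CCCCCCC(=O)C(C)C[N+]1=CC(CCC1)CCCCCC[C@@H](O)[C@@H](C)C2 | intermediate
21 | target CNP0236330.1 (oxaquinolizidine 2R,3S,9R,9aS; quinolizidinone 1R,3R,9S,9aS) | C[C@@H]1CN2CCC[C@@H]3CCCCCC[C@H]4O[C@H]5[C@H](CCCCC[C@@H](C1=O)[C@H]32)CCCN5C[C@@H]4C | target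

## Step count and risks

Total steps: 10. Longest linear sequence: 9 (steps 1, 3, 4, 5, 6, 7, 8, 9, 10); step 2 is the side branch.

**Most likely to fail, first: step 10.** The ketone may be hydrosilylated in competition with the lactams. The thermodynamic outcome across the macrocycle (which quinolizidinone antipode pairs with the fixed oxaquinolizidine) is not guaranteed to be the natural one. The fallback sets out from 18 and separates carbonyl protection from lactam reduction. The ketone is masked with ethylene glycol, CH(OMe)3 and TsOH as the dioxolane ketal F1. Both lactams are then reduced to the hemiaminal level with stoichiometric Cp2Zr(H)Cl in THF, which after mild work-up gives the ketal bis-enamine F2. Treatment with 2 M HCl/THF at 50 °C removes the ketal and delivers bis-iminium 20, where the fallback rejoins the route; closure and equilibration to 21 follow as before.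

**Second: step 9.** The enone is enolisable and a lactam amidate is a modest nucleophile, so oligomers or C-Michael products may dominate. The fallback changes the macrocyclising bond; it sets out from 13 and from 3 (through acid chloride 7) and returns at 18. Amine 13 is dibenzylated (BnBr, K2CO3, MeCN) to the dibenzylamino lactam F3. Acid chloride 7 is coupled with 16 under Fe(acac)3 catalysis at −78 °C to give the enone chloro ester F4. Intermolecular aza-Michael addition of F3 to F4 (KOtBu cat., concentrated THF) gives the open-chain adduct F5. Hydrogenolysis (H2, Pd(OH)2/C, MeOH) frees the primary amine F6. NaI/K2CO3 in MeCN at 2 mM and 80 °C closes the large ring by N-alkylation to the macrocyclic amino ester F7, which lactamises in the same pot to 18.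

**Third: step 4.** No panel enzyme may give the anti (9R,10S) isomer at a useful rate and selectivity on this long-chain substrate. The fallback builds the pair by reagent-controlled C–C bond formation; it sets out from 3 (through acid chloride 7) and returns at 9. Rosenmund reduction of 7 (H2, Pd/BaSO4, 2,6-lutidine) gives the aldehyde F8. Brown crotylboration with (E)-crotyl-B(Ipc)2, made from trans-2-butene, n-BuLi/KOtBu, (−)-Ipc2BOMe and BF3·OEt2 at −78 °C, gives the anti homoallylic alcohol F9. Ozonolysis (O3, CH2Cl2/MeOH, −78 °C; Me2S) gives the hydroxy aldehyde F10, which I2 in aqueous NH3/THF oxidises to the nitrile 9.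

## Further compounds

F1 | step 10 | ethylene ketal (1,3-dioxolane) of the ketone of 18 | O=C1N2CCCC1CCCCCCC3(OCCO3)C(C)CN1CCCC(C1=O)CCCCCC[C@@H](O)[C@@H](C)C2
F2 | step 10 | ketal bis-enamine (19 with the ketone as its 1,3-dioxolane) | C1(=CN2CCC1)CCCCCCC3(OCCO3)C(C)CN1C=C(CCC1)CCCCCC[C@@H](O)[C@@H](C)C2
F3 | step 9 | 3-[(7R,8S)-9-(dibenzylamino)-7-hydroxy-8-methylnonyl]piperidin-2-one | O=C1NCCCC1CCCCCC[C@@H](O)[C@@H](C)CN(Cc1ccccc1)Cc1ccccc1
F4 | step 9 | methyl 2-(3-chloropropyl)-10-methyl-9-oxoundec-10-enoate | COC(=O)C(CCCCl)CCCCCCC(=O)C(C)=C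
F5 | step 9 | methyl 2-(3-chloropropyl)-11-{3-[(7R,8S)-9-(dibenzylamino)-7-hydroxy-8-methylnonyl]-2-oxopiperidin-1-yl}-10-methyl-9-oxoundecanoate | COC(=O)C(CCCCl)CCCCCCC(=O)C(C)CN1CCCC(C1=O)CCCCCC[C@@H](O)[C@@H](C)CN(Cc1ccccc1)Cc1ccccc1
F6 | step 9 | methyl 11-{3-[(7R,8S)-9-amino-7-hydroxy-8-methylnonyl]-2-oxopiperidin-1-yl}-2-(3-chloropropyl)-10-methyl-9-oxoundecanoate | COC(=O)C(CCCCl)CCCCCCC(=O)C(C)CN1CCCC(C1=O)CCCCCC[C@@H](O)[C@@H](C)CN
F7 | step 9 | macrocyclic secondary amine methyl ester (18 before closure of lactam A) | COC(=O)C1CCCNC[C@H](C)[C@H](O)CCCCCCC2CCCN(CC(C)C(=O)CCCCCC1)C2=O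
F8 | step 4 | methyl 2-(3-chloropropyl)-9-oxononanoate | COC(=O)C(CCCCl)CCCCCCC=O
F9 | step 4 | methyl (9R,10S)-2-(3-chloropropyl)-9-hydroxy-10-methyldodec-11-enoate | COC(=O)C(CCCCl)CCCCCC[C@@H](O)[C@@H](C)C=C
F10 | step 4 | methyl (9R,10R)-2-(3-chloropropyl)-9-hydroxy-10-methyl-11-oxoundecanoate | COC(=O)C(CCCCl)CCCCCC[C@@H](O)[C@@H](C)C=O
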